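Readings and results were generated by integration for an exercise; the scatter is artificial.

The target in the dusk run stops climbing: it reads 20% at 2.50 h, 25% at 8.00 h and 23% at 10.0 h, while the colder midnight and spring runs still rise at their last readings.

| flask | starting material | reagent | temperature | remark | time |
|---|---|---|---|---|---|
| midnight | 0.096 M | 1 equiv | 0 °C | run made earlier |  |
| dusk | 0.096 M | 2.2 equiv | 15 °C | run made earlier |  |
| spring | 0.19 M | 1.5 equiv | 0 °C | run made earlier |  |
| Tuesday's | 0.096 M | 1.50 equiv | 25 °C |  | 6.0 h |
| Saturday's | 0.096 M | 1.50 equiv | 5 °C |  | 6.0 h |

| midnight: time / h | midnight: target / % | dusk: time / h | dusk: target / % | spring: time / h | spring: target / % |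
|---|---|---|---|---|---|
| 3.00 | 2 | 2.50 | 20 | 3.00 | 7 |
| 6.00 | 2 | 5.00 | 23 | 6.00 | 10 |
| 15.0 | 8 | 8.00 | 25 | 15.0 | 22 |
| 20.0 | 13 | 10.0 | 23 | 20.0 | 27 |

(each reading ± 1.5 percentage points)

* the flask with the highest amount of target, in percent of the starting material charged ("all alike" if they lie within 1.5 percentage points) (Tuesday's / Saturday's / all alike)
* final target, as a percentage of the starting material charged, in Tuesday's
* final target, as a percentage of the starting material charged, in Saturday's



I carry one number from that stop. If target is the one draw on both partners, the dusk reading at 8.00 h gives 0.171, my ceiling quotient (a reaction quotient at its plateau): target divided by the product of free starting material and free reagent, each as a fraction of the starting-material charge. It is a reading and carries the scatter, and using it at 25 °C is my assumption.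

For Saturday's I take the spring reading at 6.00 h, 10%, as a rough level. Now I turn the question round: for Tuesday's not to stand clear above that level, its target must stop below 11.5%, so its free product must be under 0.673. But if target is the one draw, the free product at that point is 1.23, larger than the limit, so the forward rate still beats the backward one there. I therefore commit to Tuesday's ahead, unless something else holds the partners or heat lowers the quotient.

The forecast parts from me, with 13% for Tuesday's, 12% for Saturday's and the verdict all alike, saying “The two flasks are nearly tied”.

Tuesday's ends at 12.4% and Saturday's at 12.3%, so the verdict is all alike.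

    starting material + reagent ⇌ adduct (K = 3.10 /M, k = 6.20 /M/min, Ea = 64.0 kJ/mol, ΔH = 27.0 kJ/mol)
    2 starting material → self-condensation product (k = 4.40 × 10⁻⁴ /M/min, Ea = 79.0 kJ/mol)
    adduct ⇌ target (K = 0.560, k = 0.0440 /min, Ea = 92.0 kJ/mol, ΔH = −53.0 kJ/mol)
    (constants at 25 °C)

Tuesday's holds 22.1% of the charge as adduct at 6.00 h, and its free product is 0.742, smaller than the 1.23 I reckoned with. The ceiling quotient times that free product gives 12.7%. The same flask as Tuesday's but with 6.00 equiv of reagent has a free product of 1.53, for which the quotient gives 26.1%, and that flask holds 25.4% of target, clear above Saturday's.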